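- The leftover starting material A in the alder flask at 30 min carries the question. The target is roughly the charge minus A, because the two readings sum to 100% at 6.00 min.

| setting | alder | flask |
|---|---|---|
| starting material | 0.37 M | 0.37 M |
| reagent | 0.74 M | 0.740 M |
| free catalyst | 1.9 mM | 1.9 mM |
| added ligand | 1.4 mM | 1.4 mM |
| remark | the very flask that is asked about, followed so far |  |
| time |  | 30 min |

alder run (percent of the starting material charged)

| time / min | target / % | starting material / % |
|---|---|---|
| 1.50 | 13.3 | 85.9 |
| 3.00 | 23.4 | 75.8 |
| 5.00 | 35.4 | 64.8 |
| 6.00 | 39.6 | 60.6 |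

(standard deviation of a reading: 0.3 percentage points)

* concentration of target at 30 min, in M
* concentration of starting material at 30 min, in M

- the earlier runs were read with a standard deviation of 0.3 percentage points

- At 6.00 min the alder run reads k̄ = 0.0835 min⁻¹, the mean decay constant: the logarithm of charge over leftover, divided by elapsed time.
- The alder curve slows: the last interval reads a local constant k_L = 0.0670 min⁻¹, below k̄. Holding k̄ to the end gives a loose floor for A of 0.0302 M, and holding k_L after the last reading tightens it to 0.0449 M.
- For a ceiling, my reckoning takes the first interval's constant, 0.101 min⁻¹, and lets the local constant keep shrinking at the observed pace λ = 0.0870 min⁻¹. That leaves 0.114 M.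
- The geometric middle replaces the unknown curve by one mean constant after 6.00 min: A near 0.0716 M, target near 0.298 M, with an error factor of 1.59.
- The forecast gives 0.08 M (0.047 M to 0.12 M) and 0.29 M (0.25 M to 0.325 M), holding that “Some slowing therefore remains”. Its A lies inside my limits, above my middle.

- The alder flask gives 0.0648 M of starting material and 0.304 M of target, with A between the limits.

    starting material + free catalyst → catalyst intermediate A (k = 200 L mol⁻¹ min⁻¹)
    free catalyst + added ligand ⇌ idle complex (K = 1200 L mol⁻¹, k = 170 L mol⁻¹ min⁻¹)
    2 reagent → homo dimer (k = 0.140 L mol⁻¹ min⁻¹)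
    catalyst intermediate C → free catalyst + target (k = 160 min⁻¹)
    reagent + catalyst intermediate A ⇌ catalyst intermediate B (K = 19.0 L mol⁻¹, k = 71.0 L mol⁻¹ min⁻¹)
    catalyst intermediate B → by-product + catalyst intermediate C (k = 95.0 min⁻¹)

- By 30.0 min the alder flask's reagent stands at 2.70% of its own charge. Its k̄ over the whole run is 0.0581 min⁻¹, lower than at 6.00 min. A neighbouring flask, alike in all other charges and the time, holds a quarter of that reagent charge, 0.18 M, and leaves 0.227 M of starting material at 30 min; its k̄ is a quarter of the alder value: 0.0163 min⁻¹.

(The runs come from a simulation on assumed constants, noise included.)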